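The easy step is to subtract: starting material that has not become target is still there, so I count the fraction left. The problem stands here.

in all of them: starting material 0.083 M; second substrate 0.166 M; free catalyst 2.1 mM

|  | partner | protic impurity | temperature | remark | time |
|---|---|---|---|---|---|
| maple | 0.0789 M | 8.3 mM | 5 °C | the very flask that is asked about, followed so far |  |
| elm | 0.16 M | 8.3 mM | 0 °C | run made earlier |  |
| flask | 0.0789 M | 8.30 mM | 5 °C |  | 4.0 h |

| run | time / min | target / % |
|---|---|---|
| maple | 12.0 | 53 |
| maple | 40.0 | 53 |
| maple | 60.0 | 55 |
| maple | 90.0 | 59 |
| maple | 150 | 57 |
| maple | 180 | 58 |
| maple | 240 | 60 |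
| elm | 1.50 | 28 |
| elm | 3.00 | 45 |
| elm | 5.00 | 62 |
| elm | 6.00 | 67 |
| elm | 8.00 | 70 |
| elm | 10.0 | 79 |
| elm | 12.0 | 74 |

(readings scatter by 2 percentage points)

- Thursday's: at 4.0 h take out 90 % of the target then present, then wait 2.0 h
- Wednesday's: at 4.0 h add partner, 50.0 % of the amount charged, then wait 2.0 h
- Sunday's: change nothing and wait 2.0 h more
- Monday's: at 4.0 h raise the temperature by 15 K, then wait 2.0 h
- Friday's: at 4.0 h add free catalyst, 100 % of the amount charged, then wait 2.0 h

- target, in percent of the starting material first charged, at 4.0 h
- the remedy with the largest gain of target, or "none" below 2 percentage points (Thursday's / Wednesday's / Sunday's / Monday's / Friday's / none)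
- target present, with what was taken out counted in, in percent of the starting material first charged, after Wednesday's
- target present, with what was taken out counted in, in percent of the starting material first charged, after Friday's

- removed target is counted in
- candidate steps: second substrate + free catalyst <-> catalyst intermediate B; starting material + free catalyst <-> catalyst intermediate A; partner + catalyst intermediate A -> free catalyst + target; partner + catalyst intermediate B -> free catalyst + second product; second substrate + protic impurity -> quenched substrate; 2 free catalyst <-> resting dimer
- additions bring no volume worth counting

Maple's readings run from 53 % at 12.0 min to 60 % at 240 min with a scatter of 2 percentage points. They average 56.4 %, so I commit to that average at 4.0 h, which leaves 43.6 % of the starting material in maple. Elm, with 0.16 M of partner and the same catalyst but at 0 °C, reads 74 % at 12.0 min, higher than maple's average, and two settings differ between them. I therefore assume, as a working guess, that partner is the limiting reagent and that maple's 0.0789 M has gone into the two products.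

Each partner makes one target or one second product, so by my reckoning maple should hold about 0.0321 M of second product. I count protic impurity as removing its own amount of second substrate, leaving a base of 0.158 M, of which 79.7 % remains.

Two rates now matter: the fractional fall of starting material and the fractional fall of second substrate. Both draw on one partner through one catalyst, so I take their ratio as constant at one temperature. Maple's readings give about 3.65, with their scatter in it: the logarithm of the fraction left of starting material over that of second substrate, the selectivity factor.

Fresh partner in maple then goes to target, at the moment of adding, with a share of 51.3 %. Taking that opening share for all the added partner, I estimate that Wednesday's adds about 24 points and reaches about 80.4 %. The other remedies bring no partner, so I expect no gain from them, and I choose Wednesday's.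

The forecast differs: 59 % now, Friday's as best, 63 % after Wednesday's and 68 % after Friday's. Its ground is this: “catalyst is being lost into the resting dimer”.

The flask gives 57.1 % now, Wednesday's as best, 79.6 % after Wednesday's and 57.1 % after Friday's.

    second substrate + free catalyst ⇌ catalyst intermediate B (K = 7.20 /M, k = 230 /M/s, Ea = 35.0 kJ/mol, ΔH = 20.0 kJ/mol)
    starting material + free catalyst ⇌ catalyst intermediate A (K = 18.0 /M, k = 16.0 /M/s, Ea = 47.0 kJ/mol, ΔH = −46.0 kJ/mol)
    partner + catalyst intermediate A → free catalyst + target (k = 4.90 /M/s, Ea = 39.0 kJ/mol)
    partner + catalyst intermediate B → free catalyst + second product (k = 2.70 /M/s, Ea = 39.0 kJ/mol)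
    second substrate + protic impurity → quenched substrate (k = 4.50 /M/s, Ea = 53.0 kJ/mol)
    2 free catalyst ⇌ resting dimer (K = 7900 /M, k = 8.80 /M/s, Ea = 51.0 kJ/mol, ΔH = 28.0 kJ/mol)
    (constants at 5 °C)

At 240 min partner stands at 0 % of its charge, with 42.7 % of the starting material still free. Wednesday's gain of target amounts to 47.3 % of the added partner, taken over the whole addition, less than my opening share. The neighbour flask with 0.033 M of starting material ends with 63 % of its second substrate. My selectivity factor turns that into 22.4 % of starting material left, so 77.6 % of target, and the neighbour holds 79.1 %.

The earlier runs and the new flask come from a simulation with made-up constants.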